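The route rests on cutting the C5–C6 bond of the carbocycle (isochromene numbering). The key step exploits the 1,3-relationship between the C6 ketone and the sp2 carbon C4a, a masked ketone, in the cyclohexenone ring. The enolate of a methyl ketone (C5) is acylated by the C6 methyl ester, which closes the six-membered ring as a cyclohexane-1,3-dione in one operation and leaves C7 and C8 untouched. The precursor is an acyclic O-triethylsilyl 3-acetonyl citramalate diester whose two stereocentres come from one catalytic syn-selective pyruvate aldol. Regioselective enol triflation, Sonogashira coupling, one-carbon homologation at C8a and AuCl3-catalysed closure then build the pyran ring.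

Key step: step 9

Remark: atom labels C1–C8a follow the isochromene numbering of the target; the Cu(OTf)2–bis(oxazoline) pyruvate aldol is assumed to follow its established sense ((S,S)-ligand: S carbinol, syn adduct), hence the (R,R)-ligand in step 5.

Step 1
Reactants: 1 (S)-1-bromo-2-methylbutane; 2 N-methoxy-N-methylacetamide
Product: 4 (S)-4-methylhexan-2-one, via (S)-2-methylbutylmagnesium bromide 3 (not isolated)
Conditions: Mg, THF, reflux; then 2, THF, 0 °C; aq. NH4Cl
Reagents that add atoms: none
Why: Weinreb ketone synthesis: the Grignard reagent adds only once because the magnesium chelate of the tetrahedral adduct survives until work-up, and the stereocentre, which is beta to magnesium, is not touched.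

Step 2
Reactants: 4 (S)-4-methylhexan-2-one
Product: 5 (2S,4S)-4-methylhexan-2-ol
Conditions: (S)-selective alcohol dehydrogenase (ADH-A from Rhodococcus ruber), NADH (cat.), i-PrOH, phosphate buffer pH 7.5, 30 °C
Reagents that add atoms: none
Why: Ketoreductase reduction with isopropanol as the hydride source: the enzyme delivers hydride to the re face of the methyl ketone, so C2 should be set as S under enzyme control, independent of the remote C4 centre.

Step 3
Reactants: 6 4-methylpent-4-enoic acid; 7 ethanethiol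
Product: 8 S-ethyl 4-methylpent-4-enethioate
Conditions: DCC, DMAP (cat.), CH2Cl2, 0 °C to rt
Reagents that add atoms: none
Why: Steglich thioesterification through the O-acylisourea and the acylpyridinium ion, for which an unhindered acid and a nucleophilic thiol are well suited.

Step 4
Reactants: 8 S-ethyl 4-methylpent-4-enethioate
Product: 9 (Z)-1-(ethylsulfanyl)-4-methyl-1-[(trimethylsilyl)oxy]penta-1,4-diene
Conditions: LiN(i-Pr)2, THF, −78 °C; then Me3SiCl, −78 °C to rt
Reagents that add atoms: chlorotrimethylsilane, C[Si](C)(C)Cl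
Why: Kinetic enolisation of the thioester and O-silylation (silyl ketene thioacetal formation); the enolsilane geometry is not critical, since both geometries are expected to converge on the syn adduct in step 5.

Step 5
Reactants: 9 (Z)-1-(ethylsulfanyl)-4-methyl-1-[(trimethylsilyl)oxy]penta-1,4-diene; 10 methyl pyruvate
Product: 12 methyl (2R,3R)-3-[(ethylsulfanyl)carbonyl]-2-hydroxy-2,5-dimethylhex-5-enoate, via trimethylsilyl ether of the adduct 11 (not isolated)
Conditions: Cu(OTf)2 (10 mol%), (R,R)-t-Bu-box [2,2'-(propane-2,2-diyl)bis((4R)-4-tert-butyl-4,5-dihydrooxazole)] (11 mol%), THF, −78 °C; then 1 M HCl, THF, rt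
Reagents that add atoms: none
Why: Catalytic enantioselective Mukaiyama aldol addition to a chelated ketoester: the square-planar divalent copper chelate of the pyruvate exposes one carbonyl face, so the ligand enantiomer should set the carbinol carbon (C7) as R, and the open transition state that keeps the enolsilane substituent away from the metal chelate should set C8 as R (syn adduct).

Step 6
Reactants: 12 methyl (2R,3R)-3-[(ethylsulfanyl)carbonyl]-2-hydroxy-2,5-dimethylhex-5-enoate
Product: 13 methyl (2R,3R)-3-[(ethylsulfanyl)carbonyl]-2,5-dimethyl-2-[(triethylsilyl)oxy]hex-5-enoate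
Conditions: Et3SiOTf, 2,6-lutidine, CH2Cl2, 0 °C to rt
Reagents that add atoms: triethylsilyl trifluoromethanesulfonate, CC[Si](CC)(CC)OS(=O)(=O)C(F)(F)F
Why: Silylation of a tertiary alcohol with a silyl triflate and a hindered pyridine base, the standard protection of crowded carbinols; the thioester and the methyl ester are inert.

Step 7
Reactants: 13 methyl (2R,3R)-3-[(ethylsulfanyl)carbonyl]-2,5-dimethyl-2-[(triethylsilyl)oxy]hex-5-enoate; 5 (2S,4S)-4-methylhexan-2-ol
Product: 14 1-methyl 4-[(2S,4S)-4-methylhexan-2-yl] (2R,3R)-2-methyl-3-(2-methylprop-2-en-1-yl)-2-[(triethylsilyl)oxy]butanedioate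
Conditions: AgOCOCF3, Na2HPO4, toluene, 60 °C
Reagents that add atoms: none
Why: Thiophile-promoted alcoholysis of a thioester: silver binds sulfur and makes the thioester a strong enough acyl donor for a secondary alcohol, under buffered non-basic conditions that should leave C8 and the silyl ether alone.

Step 8
Reactants: 14 1-methyl 4-[(2S,4S)-4-methylhexan-2-yl] (2R,3R)-2-methyl-3-(2-methylprop-2-en-1-yl)-2-[(triethylsilyl)oxy]butanedioate
Product: 16 1-methyl 4-[(2S,4S)-4-methylhexan-2-yl] (2R,3R)-2-methyl-3-(2-oxopropyl)-2-[(triethylsilyl)oxy]butanedioate, via secondary ozonide 15 (not isolated)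
Conditions: O3, CH2Cl2, −78 °C; then Me2S, −78 °C to rt
Reagents that add atoms: ozone, [O-][O+]=O
Why: Ozonolysis of the 1,1-disubstituted alkene with reductive work-up gives the methyl ketone, and nothing else in 14 reacts with ozone at −78 °C.

Step 9
Reactants: 16 1-methyl 4-[(2S,4S)-4-methylhexan-2-yl] (2R,3R)-2-methyl-3-(2-oxopropyl)-2-[(triethylsilyl)oxy]butanedioate
Product: 18 (2S,4S)-4-methylhexan-2-yl (1R,2R)-2-methyl-3,5-dioxo-2-[(triethylsilyl)oxy]cyclohexane-1-carboxylate, via potassium diketonate 17 (not isolated)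
Conditions: KOt-Bu (2.2 equiv), THF, −20 to 0 °C; then 1 M HCl to pH 3
Reagents that add atoms: none
Why: tert-Butoxide forms the ketone enolates reversibly, the C5 enolate adds to the C6 methyl ester, methoxide leaves, and the 1,3-dione is deprotonated at once to diketonate 17, which makes the sequence irreversible. The closest known reaction is the base-mediated Claisen (Dieckmann-type) cyclisation of 5-oxohexanoates to cyclohexane-1,3-diones. The carbocycle closes by a 6-(enolexo)-exo-trig acyl substitution that forms the C5–C6 bond. No stereocentre is created; quaternary C7 cannot epimerise, and C8 is protected once the ring carries the negative charge. The step needs acylation at C6 to outrun E1cB loss of the C7 silyloxy group from a C8 ester enolate and closure onto the side-chain ester. The substrate secures this because the ketone is several pKa units more acidic than the C8 ester proton, the C8a enolate could only close a four-membered ring, and attack on the hindered secondary ester would give a strained five-membered dione from a poorer acyl donor.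

Step 10
Reactants: 18 (2S,4S)-4-methylhexan-2-yl (1R,2R)-2-methyl-3,5-dioxo-2-[(triethylsilyl)oxy]cyclohexane-1-carboxylate
Product: 19 (2S,4S)-4-methylhexan-2-yl (1R,6R)-6-methyl-5-oxo-6-[(triethylsilyl)oxy]-3-[(trifluoromethanesulfonyl)oxy]cyclohex-3-ene-1-carboxylate
Conditions: Tf2O, Et3N, CH2Cl2, −78 °C
Reagents that add atoms: trifluoromethanesulfonic anhydride, O=S(=O)(OS(=O)(=O)C(F)(F)F)C(F)(F)F
Why: O-Sulfonylation of a cyclic 1,3-dione to a vinylogous acyl triflate: the C6 oxygen lies next to the fully substituted C7 and its silyl ether, so triflation should go to the open C4a oxygen, in line with the behaviour of 4,4-disubstituted cyclohexane-1,3-diones.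

Step 11
Reactants: 20 3-(trimethylsilyl)propynal; 21 tert-butyl (triphenylphosphoranylidene)acetate
Product: 22 tert-butyl (E)-5-(trimethylsilyl)pent-2-en-4-ynoate
Conditions: CH2Cl2, 0 °C to rt
Reagents that add atoms: none
Why: Wittig olefination with a stabilised ylide, which is E-selective.

Step 12
Reactants: 22 tert-butyl (E)-5-(trimethylsilyl)pent-2-en-4-ynoate
Product: 23 tert-butyl (E)-pent-2-en-4-ynoate
Conditions: K2CO3 (0.1 equiv), MeOH, 0 °C
Reagents that add atoms: none
Why: Protodesilylation of a trimethylsilyl alkyne by methanolysis under catalytic carbonate, kept cold and brief so that the tert-butyl enoate is left alone.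

Step 13
Reactants: 19 (2S,4S)-4-methylhexan-2-yl (1R,6R)-6-methyl-5-oxo-6-[(triethylsilyl)oxy]-3-[(trifluoromethanesulfonyl)oxy]cyclohex-3-ene-1-carboxylate; 23 tert-butyl (E)-pent-2-en-4-ynoate
Product: 24 (2S,4S)-4-methylhexan-2-yl (1R,6R)-3-[(E)-5-tert-butoxy-5-oxopent-3-en-1-yn-1-yl]-6-methyl-5-oxo-6-[(triethylsilyl)oxy]cyclohex-3-ene-1-carboxylate
Conditions: Pd(PPh3)2Cl2 (5 mol%), CuI (10 mol%), Et3N, THF, rt
Reagents that add atoms: none
Why: Sonogashira coupling: the electron-poor vinyl triflate adds to zerovalent palladium at room temperature and the alkyne is delivered through copper, so the C4a–C4 bond forms with no base strong enough to touch C8.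

Step 14
Reactants: 24 (2S,4S)-4-methylhexan-2-yl (1R,6R)-3-[(E)-5-tert-butoxy-5-oxopent-3-en-1-yn-1-yl]-6-methyl-5-oxo-6-[(triethylsilyl)oxy]cyclohex-3-ene-1-carboxylate; 25 trimethyl orthoformate
Product: 27 (2S,4S)-4-methylhexan-2-yl (1R,6R)-3-[(E)-5-tert-butoxy-5-oxopent-3-en-1-yn-1-yl]-2-(dimethoxymethyl)-6-methyl-5-oxo-6-[(triethylsilyl)oxy]cyclohex-3-ene-1-carboxylate (epimers at C8a), via tert-butyldimethylsilyl dienol ether 26 (not isolated)
Conditions: t-BuMe2SiOTf, Et3N, CH2Cl2, −78 to 0 °C; filtration through Celite (pentane); then 25, Me3SiOTf (10 mol%), CH2Cl2, −78 °C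
Reagents that add atoms: none
Why: Soft enolisation followed by a vinylogous Mukaiyama reaction with an orthoester: C7 has no hydrogen, so silyl triflate and amine can only form the linear dienol ether by loss of a C8a proton, and the dimethoxycarbenium ion should attack its gamma terminus (C8a) and restore the conjugated enone; the new C8a centre does not matter because it becomes sp2 in step 15.

Step 15
Reactants: 27 (2S,4S)-4-methylhexan-2-yl (1R,6R)-3-[(E)-5-tert-butoxy-5-oxopent-3-en-1-yn-1-yl]-2-(dimethoxymethyl)-6-methyl-5-oxo-6-[(triethylsilyl)oxy]cyclohex-3-ene-1-carboxylate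
Product: 29 tert-butyl (E)-3-[(7R,8R)-7-methyl-8-{[(2S,4S)-4-methylhexan-2-yl]oxycarbonyl}-6-oxo-7-[(triethylsilyl)oxy]-7,8-dihydro-6H-isochromen-3-yl]prop-2-enoate, via C8a-formyl enol 28 (not isolated)
Conditions: AuCl3 (5 mol%), MeCN/H2O (50:1), rt
Reagents that add atoms: water, O
Why: AuCl3-catalysed cycloisomerisation of a 2-alkynyl aldehyde: the Lewis-acidic wet medium hydrolyses the acetal, the aldehyde enolises into conjugation with the enone, and its oxygen attacks the activated alkyne at C3, which is also the electrophilic delta carbon of the ynenone, in a 6-endo-dig closure followed by protodeauration.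

Step 16
Reactants: 29 tert-butyl (E)-3-[(7R,8R)-7-methyl-8-{[(2S,4S)-4-methylhexan-2-yl]oxycarbonyl}-6-oxo-7-[(triethylsilyl)oxy]-7,8-dihydro-6H-isochromen-3-yl]prop-2-enoate
Product: 30 (E)-3-[(7R,8R)-7-hydroxy-7-methyl-8-{[(2S,4S)-4-methylhexan-2-yl]oxycarbonyl}-6-oxo-7,8-dihydro-6H-isochromen-3-yl]prop-2-enoic acid
Conditions: TFA/CH2Cl2/H2O (10:10:1), 0 °C to rt
Reagents that add atoms: none
Why: Acidolysis: the tert-butyl ester fragments by an E1 pathway to the acid and the triethylsilyl ether is hydrolysed, while the secondary alkyl ester, the tertiary alcohol next to the ketone and the reversibly protonated vinylogous pyranone should survive.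

Compound list
1 | (S)-1-bromo-2-methylbutane | CC[C@H](C)CBr | starting material
2 | N-methoxy-N-methylacetamide | CC(=O)N(C)OC | starting material
3 | (S)-2-methylbutylmagnesium bromide | CC[C@H](C)C[Mg]Br | intermediate (not isolated)
4 | (S)-4-methylhexan-2-one | CC[C@H](C)CC(C)=O | intermediate
5 | (2S,4S)-4-methylhexan-2-ol | CC[C@H](C)C[C@H](C)O | intermediate
6 | 4-methylpent-4-enoic acid | C=C(C)CCC(=O)O | starting material
7 | ethanethiol | CCS | starting material
8 | S-ethyl 4-methylpent-4-enethioate | C=C(C)CCC(=O)SCC | intermediate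
9 | (Z)-1-(ethylsulfanyl)-4-methyl-1-[(trimethylsilyl)oxy]penta-1,4-diene | C=C(C)C/C=C(/O[Si](C)(C)C)SCC | intermediate
10 | methyl pyruvate | CC(=O)C(=O)OC | starting material
11 | methyl (2R,3R)-3-[(ethylsulfanyl)carbonyl]-2,5-dimethyl-2-[(trimethylsilyl)oxy]hex-5-enoate | CCSC(=O)[C@H](CC(C)=C)[C@@](C)(O[Si](C)(C)C)C(=O)OC | intermediate (not isolated)
12 | methyl (2R,3R)-3-[(ethylsulfanyl)carbonyl]-2-hydroxy-2,5-dimethylhex-5-enoate | CCSC(=O)[C@H](CC(C)=C)[C@@](C)(O)C(=O)OC | intermediate
13 | methyl (2R,3R)-3-[(ethylsulfanyl)carbonyl]-2,5-dimethyl-2-[(triethylsilyl)oxy]hex-5-enoate | CCSC(=O)[C@H](CC(C)=C)[C@@](C)(O[Si](CC)(CC)CC)C(=O)OC | intermediate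
14 | 1-methyl 4-[(2S,4S)-4-methylhexan-2-yl] (2R,3R)-2-methyl-3-(2-methylprop-2-en-1-yl)-2-[(triethylsilyl)oxy]butanedioate | CC[C@H](C)C[C@H](C)OC(=O)[C@H](CC(C)=C)[C@@](C)(O[Si](CC)(CC)CC)C(=O)OC | intermediate
15 | secondary ozonide (1,2,4-trioxolane) of 14, mixture at the trioxolane carbon | CC[C@H](C)C[C@H](C)OC(=O)[C@H](CC1(C)OCOO1)[C@@](C)(O[Si](CC)(CC)CC)C(=O)OC | intermediate (not isolated)
16 | 1-methyl 4-[(2S,4S)-4-methylhexan-2-yl] (2R,3R)-2-methyl-3-(2-oxopropyl)-2-[(triethylsilyl)oxy]butanedioate (precursor of the key step) | CC[C@H](C)C[C@H](C)OC(=O)[C@H](CC(C)=O)[C@@](C)(O[Si](CC)(CC)CC)C(=O)OC | intermediate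
17 | potassium enolate of dione 18 | CC[C@H](C)C[C@H](C)OC(=O)[C@@H]1CC(=O)C=C([O-])[C@]1(C)O[Si](CC)(CC)CC.[K+] | intermediate (not isolated)
18 | (2S,4S)-4-methylhexan-2-yl (1R,2R)-2-methyl-3,5-dioxo-2-[(triethylsilyl)oxy]cyclohexane-1-carboxylate (product of the key step; C4a and C6 carbonyls) | CC[C@H](C)C[C@H](C)OC(=O)[C@@H]1CC(=O)CC(=O)[C@]1(C)O[Si](CC)(CC)CC | intermediate
19 | (2S,4S)-4-methylhexan-2-yl (1R,6R)-6-methyl-5-oxo-6-[(triethylsilyl)oxy]-3-[(trifluoromethanesulfonyl)oxy]cyclohex-3-ene-1-carboxylate (C4a enol triflate) | CC[C@H](C)C[C@H](C)OC(=O)[C@@H]1CC(OS(=O)(=O)C(F)(F)F)=CC(=O)[C@]1(C)O[Si](CC)(CC)CC | intermediate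
20 | 3-(trimethylsilyl)propynal | C[Si](C)(C)C#CC=O | starting material
21 | tert-butyl (triphenylphosphoranylidene)acetate | CC(C)(C)OC(=O)C=P(c1ccccc1)(c1ccccc1)c1ccccc1 | starting material
22 | tert-butyl (E)-5-(trimethylsilyl)pent-2-en-4-ynoate | C[Si](C)(C)C#C/C=C/C(=O)OC(C)(C)C | intermediate
23 | tert-butyl (E)-pent-2-en-4-ynoate | C#C/C=C/C(=O)OC(C)(C)C | intermediate
24 | (2S,4S)-4-methylhexan-2-yl (1R,6R)-3-[(E)-5-tert-butoxy-5-oxopent-3-en-1-yn-1-yl]-6-methyl-5-oxo-6-[(triethylsilyl)oxy]cyclohex-3-ene-1-carboxylate | CC[C@H](C)C[C@H](C)OC(=O)[C@@H]1CC(C#C/C=C/C(=O)OC(C)(C)C)=CC(=O)[C@]1(C)O[Si](CC)(CC)CC | intermediate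
25 | trimethyl orthoformate | COC(OC)OC | starting material
26 | tert-butyldimethylsilyl dienol ether of 24 (C6 silyloxy, C5=C6 and C4a=C8a double bonds) | CC[C@H](C)C[C@H](C)OC(=O)[C@@H]1C=C(C#C/C=C/C(=O)OC(C)(C)C)C=C(O[Si](C)(C)C(C)(C)C)[C@]1(C)O[Si](CC)(CC)CC | intermediate (not isolated)
27 | (2S,4S)-4-methylhexan-2-yl (1R,6R)-3-[(E)-5-tert-butoxy-5-oxopent-3-en-1-yn-1-yl]-2-(dimethoxymethyl)-6-methyl-5-oxo-6-[(triethylsilyl)oxy]cyclohex-3-ene-1-carboxylate, epimers at C8a | CC[C@H](C)C[C@H](C)OC(=O)[C@@H]1C(C(OC)OC)C(C#C/C=C/C(=O)OC(C)(C)C)=CC(=O)[C@]1(C)O[Si](CC)(CC)CC | intermediate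
28 | C8a-hydroxymethylene tautomer of the C8a-formyl ynenone (enol geometry free, interconverting through the aldehyde) | CC[C@H](C)C[C@H](C)OC(=O)[C@@H]1C(=CO)C(C#C/C=C/C(=O)OC(C)(C)C)=CC(=O)[C@]1(C)O[Si](CC)(CC)CC | intermediate (not isolated)
29 | tert-butyl (E)-3-[(7R,8R)-7-methyl-8-{[(2S,4S)-4-methylhexan-2-yl]oxycarbonyl}-6-oxo-7-[(triethylsilyl)oxy]-7,8-dihydro-6H-isochromen-3-yl]prop-2-enoate | CC[C@H](C)C[C@H](C)OC(=O)[C@@H]1C2=COC(/C=C/C(=O)OC(C)(C)C)=CC2=CC(=O)[C@]1(C)O[Si](CC)(CC)CC | intermediate
30 | (E)-3-[(7R,8R)-7-hydroxy-7-methyl-8-{[(2S,4S)-4-methylhexan-2-yl]oxycarbonyl}-6-oxo-7,8-dihydro-6H-isochromen-3-yl]prop-2-enoic acid | CC[C@H](C)C[C@H](C)OC(=O)[C@@H]1C2=COC(/C=C/C(=O)O)=CC2=CC(=O)[C@]1(C)O | target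

Total step count: 16.
Longest linear sequence: 12 steps (steps 3–10 and 13–16, from 4-methylpent-4-enoic acid).

Steps most likely to fail

Step 9. The C8 ester enolate may form in competition and expel the C7 silyloxy group (E1cB), or the C5 enolate may close onto the side-chain ester, before the six-membered ring forms. The fallback sets out from 16 and removes the leaving-group character of the C7 oxygen instead of changing the base. The silyl ether is cleaved with HF·pyridine in THF to give the hydroxy keto diester F1. LiN(SiMe3)2 (3.2 equiv, THF, −78 to 0 °C) then turns the tertiary alcohol into a lithium alkoxide, which cannot be eliminated (the principle behind Fráter–Seebach dianion chemistry), and the ketone enolate cyclises to the hydroxy dione F2. Silylation with Et3SiOTf and 2,6-lutidine, the labile enol silyl ether being lost on aqueous work-up, returns to the route at 18.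

Step 14. The carbenium ion may attack the alpha carbon C5 of the dienol ether instead of C8a, or the silyl triflate may erode the tert-butyl ester. The fallback sets out from 24 and replaces the Lewis-acid path by a condensation with tert-butoxybis(dimethylamino)methane (toluene, 60 °C). Only C8a carries two acidic hydrogens in conjugation with the enone, so this should give the dimethylaminomethylene dienynone F3. Mild aqueous acid (AcOH/H2O) releases the formyl enol 28, and AuCl3 closes the pyran as in step 15, returning to the route at 29.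

Step 7. Acyl transfer at the crowded C8 carbonyl may be slow, so that loss of the silyl group or ketene formation with epimerisation at C8 competes. The fallback sets out from 13 and makes the ester by O-alkylation instead of acyl transfer. The thioester is cleaved with LiOH/H2O2 (THF/H2O, 0 °C) to the acid F4, (2R,3R)-4-methoxy-3-methyl-2-(2-methylprop-2-en-1-yl)-4-oxo-3-[(triethylsilyl)oxy]butanoic acid. A Mitsunobu reaction (PPh3, DIAD, THF) then joins it to (2R,4S)-4-methylhexan-2-ol F5, made from 4 with an (R)-selective ketoreductase. The carboxylate attacks the unhindered secondary carbon with inversion, which gives the (2S) ester and returns to the route at 14.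

Further compounds
F1 | step 9 | 1-methyl 4-[(2S,4S)-4-methylhexan-2-yl] (2R,3R)-2-hydroxy-2-methyl-3-(2-oxopropyl)butanedioate | CC[C@H](C)C[C@H](C)OC(=O)[C@H](CC(C)=O)[C@@](C)(O)C(=O)OC
F2 | step 9 | (2S,4S)-4-methylhexan-2-yl (1R,2R)-2-hydroxy-2-methyl-3,5-dioxocyclohexane-1-carboxylate | CC[C@H](C)C[C@H](C)OC(=O)[C@@H]1CC(=O)CC(=O)[C@]1(C)O
F3 | step 14 | C8a-(dimethylaminomethylene) derivative of dienynone 24 | CC[C@H](C)C[C@H](C)OC(=O)[C@@H]1C(=CN(C)C)C(C#C/C=C/C(=O)OC(C)(C)C)=CC(=O)[C@]1(C)O[Si](CC)(CC)CC
F4 | step 7 | (2R,3R)-4-methoxy-3-methyl-2-(2-methylprop-2-en-1-yl)-4-oxo-3-[(triethylsilyl)oxy]butanoic acid | OC(=O)[C@H](CC(C)=C)[C@@](C)(O[Si](CC)(CC)CC)C(=O)OC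
F5 | step 7 | (2R,4S)-4-methylhexan-2-ol | CC[C@H](C)C[C@@H](C)O
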